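Slowness came first in my reckoning: the enzyme drifts into the dormant form at 0.00856 s⁻¹, whereas the starting complex breaks down to product at 431 s⁻¹, so I put the working round in steady state and left that drift for last.

starting material 2.0 mM; enzyme 0.20 µM; added ligand 0.10 µM

    enzyme ⇌ dormant form (K1 = 0.22, k1 = 0.00856 s⁻¹)
    starting complex ⇌ enzyme + product (K2 = 0.0019 M, k2 = 431 s⁻¹)
    enzyme + added ligand ⇌ idle complex, settled at all times (K3 = 2.70 × 10⁸ M⁻¹)
    starting material + enzyme ⇌ starting complex (K4 = 16100 M⁻¹, k4 = 1.51 × 10⁶ M⁻¹ s⁻¹)

- the form that holds most of the catalyst when 10% of the starting material are converted (idle complex / starting complex / dormant form / enzyme)
- its share of the catalyst then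
- factor on the rate of making product when 10% of the starting material are converted if enzyme is charged twice over
- factor on the rate when 10% of the starting material are converted if enzyme is charged at 0.020 µM instead

I began with the binding of starting material and the release of product, without ligand or dormant form. At 10% conversion the flask holds 1.80 mM of starting material and 0.200 mM of product. The catalyst in the working round per free enzyme, which I call the load λ, is then 6.27: one for the enzyme, plus its rates into the starting complex over its rates out. At this stage free enzyme stands at 0.0319 µM, and each free enzyme makes product at a net 2220 s⁻¹.

Then I added the ligand. Its constant times its charge is 27.0, more than the load, so it competes with the round for free enzyme e. The charge must equal λe plus the idle complex, and the idle complex is the ligand charge times the bound fraction: the ligand's binding constant times e, over one plus that same product. This quadratic lowers e to 0.0186 µM.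

Last came the dormant form. At that rate the conversion takes about 4.83 s, in which the dormant form gathers about 0.0414 per free enzyme, less than its balance of 0.22. Adding this to the load gives 6.31 and e = 0.0185 µM. So the most catalyst sits in the starting complex, the resting state of the round, with a share of 48.7%. With the charge doubled and the same allowance, e becomes 0.0487 µM, so the rate rises by a factor of 2.63, more than double.

The forecast named the starting complex at 48.7% (range 47% to 50.5%), a doubling factor of 2.64 (2.5 to 2.8) and a factor of 0.037 (0.034 to 0.04) for the smaller charge. Its starting ground was: “The enzyme turns over quickly, so the starting complex is in steady state with free enzyme.”

The simulation gave the starting complex at 48.7% after 0.0790 min, and a doubling factor of 2.64. In that run the starting complex stood to the enzyme as 5.27, where λ minus one is 5.27. In the 0.020 µM flask the same conversion gives the same λ, and with the dormant form counted at its balance the load is 6.49. The balance then gives 6.83 × 10⁻⁴ µM of free enzyme and a rate factor of 0.0369, and the simulation of that flask gave 0.0369.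

Its constants are assumed; the flask was simulated.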